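**Plan**

1. Cuts (labdane numbering of the target): C6–C7 and C9–C10 of ring B. They divide the skeleton into a ring-A enone carrying CH2I on C5 (C1–C6, C10, C18–C20) and a nerol-derived chain ketone (C7–C9, C11–C16). C17 is added afterwards by Wittig reaction and the C7 oxygen by a last allylic hydroxylation.
2. Enabling feature: C8, the sp2 carbon of ring B, lies between C7 and C9, so as a ketone it makes both of them nucleophilic. C10 is the β-carbon of an enone whose carbonyl is C2, and C6 is a CH2–I on C5. A 1,3-dinucleophile therefore meets a 1,3-dielectrophile in a [3+3] annulation that joins two fragments of similar size at the quaternary carbon.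
3. Forward order: ring A (steps 1–7), chain from nerol (steps 8–12), ring B closed in one flask by Mukaiyama–Michael addition (C9–C10) and enolate alkylation (C6–C7) in step 13, then methylenation, reduction and oxidation-level adjustment (steps 14–18).
4. Stereochemistry: C4 from asymmetric conjugate addition; C5 from a cis-fused lactone; C10 from attack anti to CH2I; C9 by equilibration next to the C8 ketone; C2 by dissolving-metal reduction (equatorial OH); C7 by SeO2 (axial OH); 13Z from nerol.

Key step: step 13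

Remark: positions in names and explanations follow the labdane numbering of the target (normal series: 5α-H, 9α-H, 10β-CH3, C19 = 4β-substituent); the ligand in step 1 is taken as the enantiomer that gives (S)-2.

**Route**

Step 1
Reactants: 1 methyl 3-oxocyclohex-1-ene-1-carboxylate
Product: 2 methyl (1S)-1-methyl-3-oxocyclohexane-1-carboxylate
Conditions: Me2Zn, (CuOTf)2·C6H6 (2.5 mol%), chiral sulfonate-bearing imidazolinium salt (carbene precursor, 5 mol%), t-BuOMe, −30 °C; then 1 M HCl
Reagents that add atoms: dimethylzinc, C[Zn]C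
Why: Copper-catalysed asymmetric conjugate addition of a methyl group to a cyclic β-ester enone is a known route to an all-carbon quaternary centre, and the chiral carbene ligand sets C4.

Step 2
Reactants: 2 methyl (1S)-1-methyl-3-oxocyclohexane-1-carboxylate
Product: 3 methyl (1S)-1-methyl-5-oxocyclohex-3-ene-1-carboxylate
Conditions: Pd(O2CCF3)2 (5 mol%), Me2SO (10 mol%), O2 (1 atm), AcOH, 80 °C
Reagents that add atoms: none
Why: Palladium-catalysed aerobic dehydrogenation of a ketone to an enone can take place on one side only, because the other β-carbon is the quaternary centre, and for the same reason it cannot run on to a phenol.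

Step 3
Reactants: 3 methyl (1S)-1-methyl-5-oxocyclohex-3-ene-1-carboxylate
Product: 5 (3aR,7aS)-7a-methyl-3,3a,7,7a-tetrahydro-2-benzofuran-1,4-dione, via hydroxymethyl ketone 4 (not isolated)
Conditions: LiN(i-Pr)2, THF, −78 °C; CH2O (gas), −78 to −40 °C; AcOH; then pyridinium p-toluenesulfonate (cat.), PhMe, 50 °C
Reagents that add atoms: formaldehyde, C=O
Why: The kinetic α′-enolate adds to formaldehyde (aldol reaction) and the new hydroxyl closes a γ-lactone onto the neighbouring ester, which is possible only when CH2O and the ester are cis, so C5 is set cis to C19 while the trans aldolate can return through retro-aldol reaction.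

Step 4
Reactants: 5 (3aR,7aS)-7a-methyl-3,3a,7,7a-tetrahydro-2-benzofuran-1,4-dione
Product: 6 (3aR,7aS)-4-hydroxy-4,7a-dimethyl-3a,4,7,7a-tetrahydro-2-benzofuran-1(3H)-one (both C4 epimers)
Conditions: MeLi, CeCl3, THF, −78 °C; then aq. NH4Cl at −78 °C
Reagents that add atoms: methyllithium, [Li]C
Why: Methylcerium dichloride adds 1,2 to the enone carbonyl without enolisation and leaves the hindered lactone alone (organocerium addition); the new carbinol centre is removed again in step 5.

Step 5
Reactants: 6 (3aR,7aS)-4-hydroxy-4,7a-dimethyl-3a,4,7,7a-tetrahydro-2-benzofuran-1(3H)-one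
Product: 7 (3aR,7aS)-4,7a-dimethyl-3,3a,7,7a-tetrahydro-2-benzofuran-1,6-dione
Conditions: pyridinium chlorochromate (C5H5NH)[CrO3Cl], 4 Å sieves, CH2Cl2, 23 °C
Reagents that add atoms: pyridinium chlorochromate, [O-][Cr](=O)(=O)Cl.c1cc[nH+]cc1
Why: Babler–Dauben oxidative transposition: the chromate ester of the tertiary allylic alcohol shifts [3,3] and is oxidised, which puts the carbonyl on C2 and the methyl-bearing alkene carbon at C10.

Step 6
Reactants: 7 (3aR,7aS)-4,7a-dimethyl-3,3a,7,7a-tetrahydro-2-benzofuran-1,6-dione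
Product: 8 (1S,6R)-6-(iodomethyl)-1,5-dimethyl-3-oxocyclohex-4-ene-1-carboxylic acid
Conditions: Me3SiI, MeCN, 60 °C; then H2O
Reagents that add atoms: iodotrimethylsilane, C[Si](C)(C)I
Why: Iodotrimethylsilane silylates the lactone carbonyl and iodide opens the ring by SN2 attack at the CH2–O carbon (C6), which should give the primary iodide and the C19 acid without touching a stereocentre.

Step 7
Reactants: 8 (1S,6R)-6-(iodomethyl)-1,5-dimethyl-3-oxocyclohex-4-ene-1-carboxylic acid
Product: 9 methyl (1S,6R)-6-(iodomethyl)-1,5-dimethyl-3-oxocyclohex-4-ene-1-carboxylate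
Conditions: Me3SiCHN2, PhMe/MeOH, 0 °C
Reagents that add atoms: (trimethylsilyl)diazomethane, C[Si](C)(C)C=[N+]=[N-]
Why: Esterification with a diazoalkane is neutral, so the γ-(iodomethyl) enone is not exposed to a base that would eliminate HI.

Step 8
Reactants: 10 nerol, (2Z)-3,7-dimethylocta-2,6-dien-1-ol
Product: 11 tert-butyl{[(2Z)-3,7-dimethylocta-2,6-dien-1-yl]oxy}dimethylsilane
Conditions: t-BuMe2SiCl, imidazole, CH2Cl2, 23 °C
Reagents that add atoms: tert-butyldimethylsilyl chloride, CC(C)(C)[Si](C)(C)Cl
Why: Standard silylation of the primary allylic alcohol; the Z alkene of nerol becomes C13=C14 of the target.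

Step 9
Reactants: 11 tert-butyl{[(2Z)-3,7-dimethylocta-2,6-dien-1-yl]oxy}dimethylsilane
Product: 12 tert-butyl{[(2Z)-5-(3,3-dimethyloxiran-2-yl)-3-methylpent-2-en-1-yl]oxy}dimethylsilane (racemic at the epoxide)
Conditions: m-CPBA (1.0 equiv), NaHCO3, CH2Cl2, −20 °C
Reagents that add atoms: 3-chloroperoxybenzoic acid, OOC(=O)c1cccc(Cl)c1
Why: Prilezhaev epoxidation should go to the distal trisubstituted alkene, which is more electron-rich than the alkene carrying the allylic silyloxy group.

Step 10
Reactants: 12 tert-butyl{[(2Z)-5-(3,3-dimethyloxiran-2-yl)-3-methylpent-2-en-1-yl]oxy}dimethylsilane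
Product: 13 (4Z)-6-[(tert-butyldimethylsilyl)oxy]-4-methylhex-4-enal
Conditions: H5IO6, THF/Et2O, 0 °C
Reagents that add atoms: none
Why: Periodic acid opens the epoxide and cleaves the resulting diol (Malaprade cleavage) to the aldehyde whose carbonyl carbon becomes C9, with loss of acetone.

Step 11
Reactants: 13 (4Z)-6-[(tert-butyldimethylsilyl)oxy]-4-methylhex-4-enal
Product: 14 tert-butyl{[(2Z)-6,6-dibromo-3-methylhex-2-en-1-yl]oxy}dimethylsilane
Conditions: P(OPh)3, Br2, Et3N, CH2Cl2, −78 °C
Reagents that add atoms: bromine, BrBr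
Why: Preformed triphenyl phosphite dibromide converts an aldehyde into its geminal dibromide at low temperature without free bromine, so the alkene and the silyl ether should survive.

Step 12
Reactants: 14 tert-butyl{[(2Z)-6,6-dibromo-3-methylhex-2-en-1-yl]oxy}dimethylsilane
Product: 15 (2Z,6Z)-2,8-bis[(tert-butyldimethylsilyl)oxy]-6-methylocta-2,6-diene
Conditions: Zn, TiCl4, TMEDA, PbCl2 (cat.), t-BuMe2SiOAc, THF, 23 °C
Reagents that add atoms: tert-butyldimethylsilyl acetate, CC(=O)O[Si](C)(C)C(C)(C)C
Why: Takai–Utimoto alkylidenation of a silyl ester by the zinc–titanium carbenoid from the dibromide gives the Z silyl enol ether with the double bond fixed between C8 and C9, which enolisation of the methyl ketone could not secure.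

Step 13
Reactants: 9 methyl (1S,6R)-6-(iodomethyl)-1,5-dimethyl-3-oxocyclohex-4-ene-1-carboxylate; 15 (2Z,6Z)-2,8-bis[(tert-butyldimethylsilyl)oxy]-6-methylocta-2,6-diene
Product: 18 methyl 2,15-bis[(tert-butyldimethylsilyl)oxy]-8-oxo-17-norlabda-1,13Z-dien-19-oate, via Michael adduct 16 (not isolated), via C9-epimeric decalone 17 (not isolated)
Conditions: HNTf2 (5 mol%), CH2Cl2, −78 to −40 °C; then KN(SiMe3)2, THF, −78 to 0 °C; then t-BuOH, 23 °C
Reagents that add atoms: none
Why: Catalytic HNTf2 turns a little of 15 into t-BuMe2SiNTf2, which activates the enone of 9 at oxygen; C9 of the enol ether adds to C10 (Mukaiyama–Michael reaction) and the silyl group passes on to the C2 oxygen, so that 16 holds a free C8 methyl ketone while the C2 carbonyl stays masked as an enol ether. KN(SiMe3)2 then takes a proton from the C7 methyl group (the other α-carbon, C9, is a hindered methine) and the enolate displaces iodide at C6; the closest known reaction types are the silyl-triflimide-catalysed Mukaiyama–Michael addition and the intramolecular alkylation of a kinetic ketone enolate, joined here as an α,α′-annulation of a ketone onto a 1,3-dielectrophile. Ring B closes in the 6-(enolendo)-exo-tet mode through a chair. C10 is controlled by C5: allylic 1,2-strain against the C10 methyl group holds CH2I axial on the β face, the nucleophile enters axially on the α face, and the methyl group ends β, trans to H-5; C9 is controlled by equilibration next to the C8 ketone (KOC(CH3)3 formed from t-BuOH) to the equatorial side chain. The step needs 1,4- over 1,2-addition (the aldol-type 1,2-adduct reverts under the silyl Lewis acid), C- over O-alkylation (soft iodide, chair-like six-membered transition state) and substitution over loss of HI (ring closure is intramolecular and run cold).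

Step 14
Reactants: 18 methyl 2,15-bis[(tert-butyldimethylsilyl)oxy]-8-oxo-17-norlabda-1,13Z-dien-19-oate
Product: 20 methyl 15-hydroxy-2-oxolabda-8(17),13Z-dien-19-oate, via silyl enol ether triene 19 (not isolated)
Conditions: Ph3PCH3Br, KN(SiMe3)2, PhMe, 90 °C; then n-Bu4NF, AcOH, THF, 23 °C
Reagents that add atoms: methyltriphenylphosphonium bromide, C[P+](c1ccccc1)(c1ccccc1)c1ccccc1.[Br-]
Why: Wittig methylenation of the hindered C8 ketone installs C17 while the C2 carbonyl is still masked as its silyl enol ether, and buffered fluoride then frees the C2 ketone and the C15 alcohol.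

Step 15
Reactants: 20 methyl 15-hydroxy-2-oxolabda-8(17),13Z-dien-19-oate
Product: 21 labda-8(17),13Z-diene-2α,15,19-triol
Conditions: Li, NH3 (l), THF, EtOH, −78 to −33 °C; then NH4Cl
Reagents that add atoms: none
Why: Dissolving-metal reduction should give the thermodynamically favoured equatorial 2α-alcohol, which hydride reagents cannot deliver past the axial C19 and C20 groups, and it reduces the ester to the C19 carbinol (Bouveault–Blanc reduction) while the allylic alkoxide and the isolated alkenes stay inert.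

Step 16
Reactants: 21 labda-8(17),13Z-diene-2α,15,19-triol
Product: 22 2α,19-dihydroxylabda-8(17),13Z-dien-15-al
Conditions: MnO2, CH2Cl2, 23 °C
Reagents that add atoms: none
Why: Manganese dioxide oxidises only the allylic primary alcohol and keeps the Z geometry, as in the oxidation of nerol to neral.

Step 17
Reactants: 22 2α,19-dihydroxylabda-8(17),13Z-dien-15-al
Product: 23 19-acetoxy-2α-hydroxylabda-8(17),13Z-dien-15-al
Conditions: AcCl, 2,4,6-collidine, CH2Cl2, −78 °C
Reagents that add atoms: acetyl chloride, CC(Cl)=O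
Why: Acetyl chloride with collidine at low temperature acylates a primary alcohol much faster than a secondary one, so C19 should be acetylated in the presence of the 2α-hydroxyl group.

Step 18
Reactants: 23 19-acetoxy-2α-hydroxylabda-8(17),13Z-dien-15-al
Product: 24 19-acetoxy-2α,7α-dihydroxylabda-8(17),13Z-dien-15-al (CNP0249702.2)
Conditions: SeO2 (0.3 equiv), t-BuOOH, CH2Cl2, 23 °C
Reagents that add atoms: tert-butyl hydroperoxide, CC(C)(C)OO
Why: Selenium dioxide (ene reaction, then [2,3]-sigmatropic shift) hydroxylates the ring CH2 next to the exocyclic alkene from the α face to give the axial 7α-alcohol, the usual outcome for methylenecyclohexanes of this type, while the conjugated enal alkene is too electron-poor to react.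

**Compound list**

1 | methyl 3-oxocyclohex-1-ene-1-carboxylate | COC(=O)C1=CC(=O)CCC1 | starting material
2 | methyl (1S)-1-methyl-3-oxocyclohexane-1-carboxylate | O=C1C[C@@](C)(C(=O)OC)CCC1 | intermediate
3 | methyl (1S)-1-methyl-5-oxocyclohex-3-ene-1-carboxylate | O=C1C[C@@](C)(C(=O)OC)CC=C1 | intermediate
4 | methyl (1S)-6-(hydroxymethyl)-1-methyl-5-oxocyclohex-3-ene-1-carboxylate (both C6 epimers) | OCC1[C@@](C)(C(=O)OC)CC=CC1=O | intermediate
5 | (3aR,7aS)-7a-methyl-3,3a,7,7a-tetrahydro-2-benzofuran-1,4-dione (cis-fused lactone) | O1C[C@H]2[C@@](C)(C1=O)CC=CC2=O | intermediate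
6 | (3aR,7aS)-4-hydroxy-4,7a-dimethyl-3a,4,7,7a-tetrahydro-2-benzofuran-1(3H)-one (both C4 epimers) | O1C[C@H]2[C@@](C)(C1=O)CC=CC2(C)O | intermediate
7 | (3aR,7aS)-4,7a-dimethyl-3,3a,7,7a-tetrahydro-2-benzofuran-1,6-dione | O1C[C@H]2[C@@](C)(C1=O)CC(=O)C=C2C | intermediate
8 | (1S,6R)-6-(iodomethyl)-1,5-dimethyl-3-oxocyclohex-4-ene-1-carboxylic acid | IC[C@H]1[C@@](C)(C(=O)O)CC(=O)C=C1C | intermediate
9 | methyl (1S,6R)-6-(iodomethyl)-1,5-dimethyl-3-oxocyclohex-4-ene-1-carboxylate | IC[C@H]1[C@@](C)(C(=O)OC)CC(=O)C=C1C | intermediate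
10 | nerol, (2Z)-3,7-dimethylocta-2,6-dien-1-ol | CC(C)=CCC/C(C)=C\CO | starting material
11 | tert-butyl{[(2Z)-3,7-dimethylocta-2,6-dien-1-yl]oxy}dimethylsilane | CC(C)=CCC/C(C)=C\CO[Si](C)(C)C(C)(C)C | intermediate
12 | tert-butyl{[(2Z)-5-(3,3-dimethyloxiran-2-yl)-3-methylpent-2-en-1-yl]oxy}dimethylsilane (racemic at the epoxide) | CC1(C)OC1CC/C(C)=C\CO[Si](C)(C)C(C)(C)C | intermediate
13 | (4Z)-6-[(tert-butyldimethylsilyl)oxy]-4-methylhex-4-enal | O=CCC/C(C)=C\CO[Si](C)(C)C(C)(C)C | intermediate
14 | tert-butyl{[(2Z)-6,6-dibromo-3-methylhex-2-en-1-yl]oxy}dimethylsilane | BrC(Br)CC/C(C)=C\CO[Si](C)(C)C(C)(C)C | intermediate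
15 | (2Z,6Z)-2,8-bis[(tert-butyldimethylsilyl)oxy]-6-methylocta-2,6-diene | C/C(O[Si](C)(C)C(C)(C)C)=C/CC/C(C)=C\CO[Si](C)(C)C(C)(C)C | intermediate
16 | methyl 2,15-bis[(tert-butyldimethylsilyl)oxy]-6-iodo-8-oxo-17-nor-6,7-secolabda-1,13Z-dien-19-oate (5α-H, 10β-CH3, both C9 epimers) | IC[C@H]1[C@@](C)(C(=O)OC)CC(O[Si](C)(C)C(C)(C)C)=C[C@]1(C)C(CC/C(C)=C\CO[Si](C)(C)C(C)(C)C)C(C)=O | intermediate
17 | methyl 2,15-bis[(tert-butyldimethylsilyl)oxy]-8-oxo-17-norlabda-1,13Z-dien-19-oate (both C9 epimers) | O=C1CC[C@H]2[C@@](C)(C(=O)OC)CC(O[Si](C)(C)C(C)(C)C)=C[C@]2(C)C1CC/C(C)=C\CO[Si](C)(C)C(C)(C)C | intermediate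
18 | methyl 2,15-bis[(tert-butyldimethylsilyl)oxy]-8-oxo-17-norlabda-1,13Z-dien-19-oate (9α-H, side chain equatorial) | O=C1CC[C@H]2[C@@](C)(C(=O)OC)CC(O[Si](C)(C)C(C)(C)C)=C[C@]2(C)[C@H]1CC/C(C)=C\CO[Si](C)(C)C(C)(C)C | intermediate
19 | methyl 2,15-bis[(tert-butyldimethylsilyl)oxy]labda-1,8(17),13Z-trien-19-oate | C=C1CC[C@H]2[C@@](C)(C(=O)OC)CC(O[Si](C)(C)C(C)(C)C)=C[C@]2(C)[C@H]1CC/C(C)=C\CO[Si](C)(C)C(C)(C)C | intermediate
20 | methyl 15-hydroxy-2-oxolabda-8(17),13Z-dien-19-oate | C=C1CC[C@H]2[C@@](C)(C(=O)OC)CC(=O)C[C@]2(C)[C@H]1CC/C(C)=C\CO | intermediate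
21 | labda-8(17),13Z-diene-2α,15,19-triol | C=C1CC[C@H]2[C@@](C)(CO)C[C@H](O)C[C@]2(C)[C@H]1CC/C(C)=C\CO | intermediate
22 | 2α,19-dihydroxylabda-8(17),13Z-dien-15-al | C=C1CC[C@H]2[C@@](C)(CO)C[C@H](O)C[C@]2(C)[C@H]1CC/C(C)=C\C=O | intermediate
23 | 19-acetoxy-2α-hydroxylabda-8(17),13Z-dien-15-al | C=C1CC[C@H]2[C@@](C)(COC(C)=O)C[C@H](O)C[C@]2(C)[C@H]1CC/C(C)=C\C=O | intermediate
24 | 19-acetoxy-2α,7α-dihydroxylabda-8(17),13Z-dien-15-al (CNP0249702.2) | C=C1[C@H](O)C[C@H]2[C@@](C)(COC(C)=O)C[C@H](O)C[C@]2(C)[C@H]1CC/C(C)=C\C=O | target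

**Totals**

Total step count: 18. Longest linear sequence: 13 steps (steps 1–7, then 13–18); the chain fragment takes 5 steps (8–12) before the union.

**Three steps most likely to fail**

Step 13. The Mukaiyama–Michael addition may stall at the hindered, fully substituted β-carbon or divert to 1,2-addition, and the base may eliminate HI instead of closing the ring. The fallback replaces the ketone enol ether by an allylsilane that brings the exocyclic alkene with it; it sets out from 13 and 9 and returns at 20.
- Aldehyde 13 would be taken by Horner–Wadsworth–Emmons reaction with triethyl 2-(trimethylsilylmethyl)phosphonoacetate (NaH, THF) to ethyl ester F1.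
- i-Bu2AlH would give allylic alcohol F2, and Corey–Kim chlorination (N-chlorosuccinimide, Me2S) would give allylic chloride F3, an allylsilane that also carries an allyl chloride.
- TiCl4-promoted Hosomi–Sakurai addition of F3 to enone 9 (CH2Cl2, −78 °C) should form C9–C10 anti to CH2I and give iodo chloride F4 with the C8=C17 alkene in place.
- n-Bu3SnH/AIBN (slow addition, PhH, 80 °C) should generate the C6 radical, which closes ring B in the 6-endo mode onto the terminal alkene carbon and expels chlorine to give silyl ether F5. C9 is not controlled in this variant, so separation from the C9 epimer may be needed.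
- n-Bu4NF would then give 20.

Step 3. Formaldehyde may polymerise or add twice, the aldolate may revert, and the alkoxide base may eliminate the acyloxy group from the β-acyloxy ketone once the lactone has formed. The fallback avoids the lithium aldolate; it sets out from 3 and returns at 5. LiN(i-Pr)2/Me3SiCl would give silyloxy diene F6; hydroxymethylation of F6 with aqueous formaldehyde and Yb(OTf)3 (THF/H2O, 23 °C, a Lewis-acid-catalysed Mukaiyama aldol reaction in water) should give 4 under near-neutral conditions, and pyridinium p-toluenesulfonate would close the lactone to 5.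

Step 18. Selenous acid may isomerise the Z enal to E, the new allylic alcohol may be over-oxidised to the enone, and other allylic positions may be attacked. The fallback hydroxylates before the enal exists; it sets out from 21 and returns at 24.
- AcCl (2.2 equiv)/collidine at low temperature should acetylate both primary alcohols and give diacetate F7.
- SeO2/t-BuOOH should hydroxylate C7 of F7, whose side-chain alkene is deactivated by its allylic acetate, to give hydroxy diacetate F8.
- K2CO3/MeOH at 0 °C should remove the unhindered allylic acetate faster than the neopentyl one and give allylic alcohol F9.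
- TEMPO/PhI(OAc)2 would oxidise the primary allylic alcohol of F9 to the aldehyde and give 24.

**Further compounds**

F1 | step 13 | ethyl (6Z)-8-[(tert-butyldimethylsilyl)oxy]-6-methyl-2-[(trimethylsilyl)methyl]octa-2,6-dienoate (2-ene as E/Z mixture) | CCOC(=O)C(C[Si](C)(C)C)=CCC/C(C)=C\CO[Si](C)(C)C(C)(C)C
F2 | step 13 | (6Z)-8-[(tert-butyldimethylsilyl)oxy]-6-methyl-2-[(trimethylsilyl)methyl]octa-2,6-dien-1-ol | OCC(C[Si](C)(C)C)=CCC/C(C)=C\CO[Si](C)(C)C(C)(C)C
F3 | step 13 | tert-butyl{[(2Z)-7-(chloromethyl)-3-methyl-8-(trimethylsilyl)octa-2,6-dien-1-yl]oxy}dimethylsilane | ClCC(C[Si](C)(C)C)=CCC/C(C)=C\CO[Si](C)(C)C(C)(C)C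
F4 | step 13 | methyl 15-[(tert-butyldimethylsilyl)oxy]-7-chloro-6-iodo-2-oxo-6,7-secolabda-8(17),13Z-dien-19-oate (C9 epimers) | IC[C@H]1[C@@](C)(C(=O)OC)CC(=O)C[C@]1(C)C(CC/C(C)=C\CO[Si](C)(C)C(C)(C)C)C(=C)CCl
F5 | step 13 | methyl 15-[(tert-butyldimethylsilyl)oxy]-2-oxolabda-8(17),13Z-dien-19-oate | C=C1CC[C@H]2[C@@](C)(C(=O)OC)CC(=O)C[C@]2(C)[C@H]1CC/C(C)=C\CO[Si](C)(C)C(C)(C)C
F6 | step 3 | methyl (1S)-1-methyl-3-[(trimethylsilyl)oxy]cyclohexa-2,4-diene-1-carboxylate | C[Si](C)(C)OC1=C[C@@](C)(C(=O)OC)CC=C1
F7 | step 18 | 15,19-diacetoxylabda-8(17),13Z-dien-2α-ol | C=C1CC[C@H]2[C@@](C)(COC(C)=O)C[C@H](O)C[C@]2(C)[C@H]1CC/C(C)=C\COC(C)=O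
F8 | step 18 | 15,19-diacetoxylabda-8(17),13Z-diene-2α,7α-diol | C=C1[C@H](O)C[C@H]2[C@@](C)(COC(C)=O)C[C@H](O)C[C@]2(C)[C@H]1CC/C(C)=C\COC(C)=O
F9 | step 18 | 19-acetoxylabda-8(17),13Z-diene-2α,7α,15-triol | C=C1[C@H](O)C[C@H]2[C@@](C)(COC(C)=O)C[C@H](O)C[C@]2(C)[C@H]1CC/C(C)=C\CO
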